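**Plan** (germacrane numbering: ring C1–C10, lactone carbons C11–C13, C14 = methyl on C10, C15 = CH2OH on C4)
1. Retrosynthesis: remove the angelate and the 1,10-epoxide (back to E-C1=C10), open the lactone (C6–O and C7–C11) to a C6 ketone, and return the C4=C5/15-OH unit to a saturated C4–CH2OH.
2. The ten-membered ring then contains C6(=O)–C7–C8–C9–C10(CH3)=C1, a δ,ε-unsaturated ketone. Cutting C8–C9 by a retro-oxy-Cope shift gives a trans-1,2-dialkenylcyclohexanol in which C1–C6 is a bond of the six-membered ring C1–C6.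
3. Forward: (S)-cyclohex-3-enecarboxylic acid → 5-substituted cyclohexenone → epoxy ketone → semipinacol shift → ketone 10; alkoxyvinyl group onto C6; anionic oxy-Cope ring expansion (six → ten) with alkylation of the enolate at C7 in the same flask.
4. Then C4=C5 is made inside a temporary five-membered ketal ring (O15–C6), followed by the γ-lactone, the methylene, the angelate and the epoxide.
5. Stereochemistry: the acid centre directs the epoxide (C2); the semipinacol shift fixes C1 trans to O2; the chair [3,3] shift with an E-enol ether turns C1/C6 into C8; C7 comes from alkylation anti to C8–C9; C6 from hydride reduction; the C4=C5 geometry from a selenoxide syn-elimination within the five-membered ring; the epoxide from C2–OH-directed peracid attack.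

Key step: step 12

Remark: the ketal carbon made in step 13 and the aminomethyl-bearing carbon of the Mannich intermediates of step 18 arise as epimer mixtures and are written without descriptors; both centres are removed later.

**Step 1**
Reactants: 1 (S)-cyclohex-3-ene-1-carboxylic acid
Product: 2 (1S,4S,5S)-4-iodo-6-oxabicyclo[3.2.1]octan-7-one
Conditions: I2, KI, NaHCO3, H2O/CH2Cl2, 0 °C → rt
Reagents that add atoms: iodine, II
Why: Iodolactonisation: the carboxylate opens the iodonium ion at the nearer alkene carbon, which should give the cis-bridged γ-lactone with iodine trans to the lactone oxygen, so the acid centre fixes both new centres.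

**Step 2**
Reactants: 2 (1S,4S,5S)-4-iodo-6-oxabicyclo[3.2.1]octan-7-one
Product: 3 (1S,5S)-6-oxabicyclo[3.2.1]oct-3-en-7-one
Conditions: DBU, toluene, 110 °C
Reagents that add atoms: none
Why: E2 dehydroiodination: the only anti hydrogen on a carbon that bears no oxygen is removed, which should place the alkene allylic to the lactone oxygen.

**Step 3**
Reactants: 3 (1S,5S)-6-oxabicyclo[3.2.1]oct-3-en-7-one
Product: 4 (1S,5S)-5-(hydroxymethyl)cyclohex-2-en-1-ol
Conditions: LiAlH4, THF, 0 °C
Reagents that add atoms: none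
Why: Hydride reduction of the lactone should give the cis-1,3 diol without touching either stereocentre.

**Step 4**
Reactants: 4 (1S,5S)-5-(hydroxymethyl)cyclohex-2-en-1-ol
Product: 5 (1S,5S)-5-[(tert-butyldimethylsilyloxy)methyl]cyclohex-2-en-1-ol
Conditions: TBSCl, imidazole, CH2Cl2, −20 °C
Reagents that add atoms: tert-butyldimethylsilyl chloride, CC(C)(C)[Si](C)(C)Cl
Why: Silylation should occur selectively at the primary hydroxyl, the secondary allylic one being more hindered.

**Step 5**
Reactants: 5 (1S,5S)-5-[(tert-butyldimethylsilyloxy)methyl]cyclohex-2-en-1-ol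
Product: 6 (S)-5-[(tert-butyldimethylsilyloxy)methyl]cyclohex-2-en-1-one
Conditions: MnO2, CH2Cl2, rt
Reagents that add atoms: none
Why: Allylic oxidation with MnO2 should give the enone and leave the silyl ether and the remote stereocentre unchanged.

**Step 6**
Reactants: 6 (S)-5-[(tert-butyldimethylsilyloxy)methyl]cyclohex-2-en-1-one
Product: 7 (1S,4S,6S)-4-[(tert-butyldimethylsilyloxy)methyl]-7-oxabicyclo[4.1.0]heptan-2-one
Conditions: H2O2 (30% aq.), NaOH (cat.), MeOH, 0 °C
Reagents that add atoms: hydrogen peroxide, OO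
Why: Weitz–Scheffer epoxidation: hydroperoxide should add to the β-carbon anti to the ring substituent, as in 5-substituted cyclohexenones, so the epoxide is trans to the silyloxymethyl group (this oxygen becomes O2).

**Step 7**
Reactants: 7 (1S,4S,6S)-4-[(tert-butyldimethylsilyloxy)methyl]-7-oxabicyclo[4.1.0]heptan-2-one
Product: 8 (1S,2S,4S,6S)-4-[(tert-butyldimethylsilyloxy)methyl]-2-(prop-1-en-2-yl)-7-oxabicyclo[4.1.0]heptan-2-ol
Conditions: CH2=C(CH3)MgBr, THF, −78 °C
Reagents that add atoms: isopropenylmagnesium bromide, CC(=C)[Mg]Br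
Why: Grignard 1,2-addition should occur from the face opposite the epoxide oxygen, giving the tertiary alcohol with hydroxyl cis to the epoxide and isopropenyl antiperiplanar to the neighbouring epoxide C–O bond.

**Step 8**
Reactants: 8 (1S,2S,4S,6S)-4-[(tert-butyldimethylsilyloxy)methyl]-2-(prop-1-en-2-yl)-7-oxabicyclo[4.1.0]heptan-2-ol
Product: 9 (2R,3S,5S)-5-[(tert-butyldimethylsilyloxy)methyl]-3-hydroxy-2-(prop-1-en-2-yl)cyclohexan-1-one
Conditions: ZnBr2 (0.3 equiv), CH2Cl2, 0 °C
Reagents that add atoms: none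
Why: Semipinacol rearrangement of the 2,3-epoxy tertiary alcohol: isopropenyl should migrate with inversion to the epoxide carbon next to the carbinol, which sets C1 with isopropenyl trans to the retained hydroxyl and regenerates the ketone.

**Step 9**
Reactants: 9 (2R,3S,5S)-5-[(tert-butyldimethylsilyloxy)methyl]-3-hydroxy-2-(prop-1-en-2-yl)cyclohexan-1-one
Product: 10 (2R,3S,5S)-5-[(tert-butyldimethylsilyloxy)methyl]-2-(prop-1-en-2-yl)-3-(triisopropylsilyloxy)cyclohexan-1-one
Conditions: TIPSOTf, 2,6-lutidine, CH2Cl2, −78 °C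
Reagents that add atoms: triisopropylsilyl triflate, CC(C)[Si](C(C)C)(C(C)C)OS(=O)(=O)C(F)(F)F
Why: Silylation under non-nucleophilic base at low temperature should cap the aldol hydroxyl before it can eliminate and gives a group that does not migrate in the later alkoxide steps.

**Step 10**
Reactants: 11 4-methoxybenzyl alcohol
Product: 12 1-{[(E)-1,2-dichloroethenyl]oxymethyl}-4-methoxybenzene
Conditions: KH, trichloroethylene, THF, 0 °C → rt
Reagents that add atoms: trichloroethylene, ClC=C(Cl)Cl
Why: The alkoxide should add to dichloroacetylene formed in the flask from trichloroethylene, giving the E-dichlorovinyl ether (addition–elimination synthesis of ynol ether precursors).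

**Step 11**
Reactants: 10 (2R,3S,5S)-5-[(tert-butyldimethylsilyloxy)methyl]-2-(prop-1-en-2-yl)-3-(triisopropylsilyloxy)cyclohexan-1-one; 12 1-{[(E)-1,2-dichloroethenyl]oxymethyl}-4-methoxybenzene
Product: 15 (1R,2R,3S,5S)-5-[(tert-butyldimethylsilyloxy)methyl]-1-[(E)-2-(4-methoxybenzyloxy)ethenyl]-2-(prop-1-en-2-yl)-3-(triisopropylsilyloxy)cyclohexan-1-ol, via lithium (4-methoxybenzyloxy)acetylide 13 (not isolated), via lithium alkoxide of the alkoxyethynyl carbinol 14 (not isolated)
Conditions: 12, n-BuLi (2.1 equiv), THF, −78 → −40 °C; 10, −78 °C; then LiAlH4, −78 → 0 °C; Rochelle salt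
Reagents that add atoms: none
Why: Butyllithium should convert 12 into the lithium alkoxyacetylide, which adds to the ketone from the face opposite both the neighbouring isopropenyl group and the silyloxymethyl group; the propargylic alkoxide then directs trans-hydroalumination to the E-enol ether.

**Step 12**
Reactants: 15 (1R,2R,3S,5S)-5-[(tert-butyldimethylsilyloxy)methyl]-1-[(E)-2-(4-methoxybenzyloxy)ethenyl]-2-(prop-1-en-2-yl)-3-(triisopropylsilyloxy)cyclohexan-1-ol
Product: 17 methyl [(2S,4S,7R,8S)-4-[(tert-butyldimethylsilyloxy)methyl]-8-(4-methoxybenzyloxy)-10-methyl-6-oxo-2-(triisopropylsilyloxy)cyclodec-1(10)E-en-7-yl]acetate (germacrane numbering), via potassium enolate of the ring-expanded ketone 16 (not isolated)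
Conditions: KHMDS, 18-crown-6, THF, −78 → 0 °C; then BrCH2CO2Me, −78 °C
Reagents that add atoms: methyl bromoacetate, COC(=O)CBr
Why: The tertiary potassium alkoxide weakens the C1–C6 ring bond, so the 1,5-diene C9=C10–C1–C6–C7=C8 should undergo a [3,3] shift through a chair with both alkenyl groups equatorial, forming C8–C9 and the potassium enolate 16; the closest known reaction type is the anionic oxy-Cope ring expansion of trans-1,2-dialkenylcyclohexanols to (E)-cyclodec-5-enones with alkylation of the enolate in the same flask. The ten-membered ring is closed by a four-atom ring expansion of the cyclohexane (the C1–C6 bond is exchanged for C8–C9), not by an end-to-end cyclisation, so no high dilution is needed. C8 is set in the chair: the E-enol ether holds the benzyloxy group equatorial and the (1R,6R) pair of 15 (germacrane C1 and C6) is transcribed into 8S, while the equatorial ring bond C1–C2 gives the E geometry of C1=C10. C7 is set in the alkylation: H8 eclipses the enolate to avoid A(1,3) strain, C9 lies on the inner face, and methyl bromoacetate should add to the outer face anti to the C8–C9 bond, giving 7R. The step needs chair over boat selectivity (secured by the trans-diequatorial alkenyl groups), C- over O-alkylation, and survival of the β-alkoxy enolate; for the last, the shift is run at or below 0 °C and the enolate is alkylated at −78 °C.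

**Step 13**
Reactants: 17 methyl [(2S,4S,7R,8S)-4-[(tert-butyldimethylsilyloxy)methyl]-8-(4-methoxybenzyloxy)-10-methyl-6-oxo-2-(triisopropylsilyloxy)cyclodec-1(10)E-en-7-yl]acetate
Product: 18 cyclic mixed methyl ketal of 17 (tetrahydrofuran ring C4–C5–C6–O–C15 with methoxy on C6; C15 silyl group removed)
Conditions: CSA (cat.), MeOH, 0 °C → rt
Reagents that add atoms: methanol, CO
Why: Acidic methanol should cleave the primary silyl ether, and the freed C15 hydroxyl closes the five-membered mixed ketal on the C6 ketone, the oxocarbenium ion being taken up by the solvent (desilylation and ketalisation).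

**Step 14**
Reactants: 18 cyclic mixed methyl ketal of 17
Product: 19 bridged 2,3-dihydrofuran (enol ether C5=C6 with the ring oxygen of C15 on C6)
Conditions: TMSOTf, iPr2NEt, CH2Cl2, −40 → 0 °C
Reagents that add atoms: none
Why: The silyl triflate should ionise the methoxy group and the hindered amine removes a proton from the less hindered C5 methylene, giving the endocyclic enol ether (ketal to enol ether elimination).

**Step 15**
Reactants: 19 bridged 2,3-dihydrofuran
Product: 21 bridged 2-methoxy-2,5-dihydrofuran (C4=C5 inside the five-membered ring; methoxy and ring oxygen on C6), via 2-methoxy-3-phenylseleno ketal 20 (not isolated)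
Conditions: PhSeCl, pyridine, MeOH/CH2Cl2, −78 °C; then H2O2 (30% aq.), pyridine, 0 °C → rt
Reagents that add atoms: methanol, CO; phenylselenenyl chloride, Cl[Se]c1ccccc1 (selenium stays only in 20)
Why: Methoxyselenenylation should put selenium on C5 on the face away from the ring bridge (cis to H4); the selenoxide then eliminates syn toward H4, its only β-hydrogen, so C4=C5 forms inside the five-membered ring with C15 and C6 cis, which is the trans geometry in the ten-membered ring (selenoxide elimination).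

**Step 16**
Reactants: 21 bridged 2-methoxy-2,5-dihydrofuran
Product: 24 (2S,6R,7R,8S)-15-hydroxy-8-(4-methoxybenzyloxy)-2-(triisopropylsilyloxy)germacra-1(10),4-dien-12,6-olide (trans-fused γ-lactone; C15 cis to C6 on C4=C5), via γ-hydroxy enone 22 (not isolated), via allylic alcohol hydroxy ester 23 (not isolated)
Conditions: PPTS, acetone/H2O, 0 °C; then NaBH4, CeCl3·7H2O, MeOH, −78 °C; then PPTS, CH2Cl2, rt
Reagents that add atoms: water, O
Why: Acetal hydrolysis should free the cis-γ-hydroxy enone, and Luche reduction is expected to deliver hydride to C6 from the outer face anti to the C7–C8 ring bond (C7–H near the carbonyl plane) to give the 6R alcohol, which closes onto the ester to the trans-fused γ-lactone (lactonisation).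

**Step 17**
Reactants: 24 (2S,6R,7R,8S)-15-hydroxy-8-(4-methoxybenzyloxy)-2-(triisopropylsilyloxy)germacra-1(10),4-dien-12,6-olide
Product: 25 15-O-tert-butyldimethylsilyl ether of 24
Conditions: TBSCl, imidazole, DMF, 0 °C
Reagents that add atoms: tert-butyldimethylsilyl chloride, CC(C)(C)[Si](C)(C)Cl
Why: Silylation of the only free hydroxyl should protect the primary allylic alcohol against the base, the oxidant and the acylation that follow.

**Step 18**
Reactants: 25 15-O-tert-butyldimethylsilyl ether of 24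
Product: 28 (2S,6R,7R,8S)-15-(tert-butyldimethylsilyloxy)-8-(4-methoxybenzyloxy)-2-(triisopropylsilyloxy)germacra-1(10),4,11(13)-trien-12,6-olide, via dimethylaminomethyl lactone 26 (not isolated), via trimethylammonium iodide 27 (not isolated)
Conditions: LiHMDS, THF, −78 °C; CH2=NMe2 I; then MeI, CH2Cl2/MeOH, rt; then aq. NaHCO3
Reagents that add atoms: dimethylmethyleneiminium iodide, C=[N+](C)C.[I-]; iodomethane, CI (stays only in 27)
Why: The lactone enolate should be aminomethylated at C11 (Mannich reaction), and quaternisation followed by base-induced elimination gives the α-methylene lactone without touching C7.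

**Step 19**
Reactants: 28 (2S,6R,7R,8S)-15-(tert-butyldimethylsilyloxy)-8-(4-methoxybenzyloxy)-2-(triisopropylsilyloxy)germacra-1(10),4,11(13)-trien-12,6-olide
Product: 29 (2S,6R,7R,8S)-15-(tert-butyldimethylsilyloxy)-8-hydroxy-2-(triisopropylsilyloxy)germacra-1(10),4,11(13)-trien-12,6-olide
Conditions: DDQ, CH2Cl2/pH 7 buffer, 0 °C
Reagents that add atoms: none
Why: Oxidative cleavage of the 4-methoxybenzyl ether should free the C8 hydroxyl under neutral conditions that spare the silyl ethers, the alkenes and the lactone.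

**Step 20**
Reactants: 29 (2S,6R,7R,8S)-15-(tert-butyldimethylsilyloxy)-8-hydroxy-2-(triisopropylsilyloxy)germacra-1(10),4,11(13)-trien-12,6-olide
Product: 30 8-O-angelate of 29
Conditions: angelic acid, 2,4,6-Cl3C6H2COCl, Et3N, toluene, rt; then 29, DMAP, rt
Reagents that add atoms: angelic acid, C/C=C(/C)C(=O)O
Why: Yamaguchi esterification through the mixed anhydride should acylate the hindered secondary alcohol with retention at C8 and without isomerising the Z-alkene of the angelate.

**Step 21**
Reactants: 30 8-O-angelate of 29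
Product: 31 (2S,6R,7R,8S)-8-angeloyloxy-2,15-dihydroxygermacra-1(10),4,11(13)-trien-12,6-olide
Conditions: HF·pyridine, pyridine, THF, 0 °C → rt
Reagents that add atoms: none
Why: Buffered fluoride should remove both silyl ethers while avoiding the alkoxide that would start an oxy-Cope shift of the 2-hydroxy-1,5-diene.

**Step 22**
Reactants: 31 (2S,6R,7R,8S)-8-angeloyloxy-2,15-dihydroxygermacra-1(10),4,11(13)-trien-12,6-olide
Product: 32 (1R,2S,6R,7R,8S,10R)-8-angeloyloxy-1,10-epoxy-2,15-dihydroxygermacra-4,11(13)-dien-12,6-olide (target, EANPDB COMP_00180)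
Conditions: mCPBA, NaHCO3, CH2Cl2, −20 → 0 °C
Reagents that add atoms: 3-chloroperoxybenzoic acid, OOC(=O)c1cccc(Cl)c1
Why: Hydroxyl-directed peracid epoxidation: H2 lies in the alkene plane to avoid A(1,3) strain with C14 and C3 fills the inner face, so the peracid should attack the outer face syn to the C2 hydroxyl and give the (1R,10R) trans-epoxide; the 1(10)-alkene is the most electron-rich, the 4,5-alkene being deactivated by two allylic oxygens.

**Compound list**
1 | (S)-cyclohex-3-ene-1-carboxylic acid | OC(=O)[C@@H]1CC=CCC1 | starting material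
2 | (1S,4S,5S)-4-iodo-6-oxabicyclo[3.2.1]octan-7-one | O=C1O[C@H]2C[C@@H]1CC[C@@H]2I | intermediate
3 | (1S,5S)-6-oxabicyclo[3.2.1]oct-3-en-7-one | O=C1O[C@H]2C[C@@H]1CC=C2 | intermediate
4 | (1S,5S)-5-(hydroxymethyl)cyclohex-2-en-1-ol | OC[C@@H]1C[C@H](O)C=CC1 | intermediate
5 | (1S,5S)-5-[(tert-butyldimethylsilyloxy)methyl]cyclohex-2-en-1-ol | CC(C)(C)[Si](C)(C)OC[C@@H]1C[C@H](O)C=CC1 | intermediate
6 | (S)-5-[(tert-butyldimethylsilyloxy)methyl]cyclohex-2-en-1-one | CC(C)(C)[Si](C)(C)OC[C@@H]1CC(=O)C=CC1 | intermediate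
7 | (1S,4S,6S)-4-[(tert-butyldimethylsilyloxy)methyl]-7-oxabicyclo[4.1.0]heptan-2-one | CC(C)(C)[Si](C)(C)OC[C@@H]1CC(=O)[C@H]2O[C@H]2C1 | intermediate
8 | (1S,2S,4S,6S)-4-[(tert-butyldimethylsilyloxy)methyl]-2-(prop-1-en-2-yl)-7-oxabicyclo[4.1.0]heptan-2-ol | CC(C)(C)[Si](C)(C)OC[C@@H]1C[C@](O)(C(C)=C)[C@H]2O[C@H]2C1 | intermediate
9 | (2R,3S,5S)-5-[(tert-butyldimethylsilyloxy)methyl]-3-hydroxy-2-(prop-1-en-2-yl)cyclohexan-1-one | CC(C)(C)[Si](C)(C)OC[C@@H]1CC(=O)[C@H](C(C)=C)[C@@H](O)C1 | intermediate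
10 | (2R,3S,5S)-5-[(tert-butyldimethylsilyloxy)methyl]-2-(prop-1-en-2-yl)-3-(triisopropylsilyloxy)cyclohexan-1-one | CC(C)(C)[Si](C)(C)OC[C@@H]1CC(=O)[C@H](C(C)=C)[C@@H](O[Si](C(C)C)(C(C)C)C(C)C)C1 | intermediate
11 | 4-methoxybenzyl alcohol | COc1ccc(CO)cc1 | starting material
12 | 1-{[(E)-1,2-dichloroethenyl]oxymethyl}-4-methoxybenzene | COc1ccc(CO/C(Cl)=C\Cl)cc1 | intermediate
13 | lithium (4-methoxybenzyloxy)acetylide (not isolated) | [Li]C#COCc1ccc(OC)cc1 | intermediate
14 | lithium alkoxide of the (4-methoxybenzyloxy)ethynyl carbinol from 10 (not isolated) | CC(C)(C)[Si](C)(C)OC[C@@H]1C[C@@](O[Li])(C#COCc2ccc(OC)cc2)[C@H](C(C)=C)[C@@H](O[Si](C(C)C)(C(C)C)C(C)C)C1 | intermediate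
15 | (1R,2R,3S,5S)-5-[(tert-butyldimethylsilyloxy)methyl]-1-[(E)-2-(4-methoxybenzyloxy)ethenyl]-2-(prop-1-en-2-yl)-3-(triisopropylsilyloxy)cyclohexan-1-ol | CC(C)(C)[Si](C)(C)OC[C@@H]1C[C@@](O)(/C=C/OCc2ccc(OC)cc2)[C@H](C(C)=C)[C@@H](O[Si](C(C)C)(C(C)C)C(C)C)C1 | intermediate
16 | potassium enolate (C6–O, C6=C7) of the ring-expanded ten-membered ketone (not isolated) | CC(C)[Si](C(C)C)(C(C)C)O[C@@H]1/C=C(C)/C[C@H](OCc2ccc(OC)cc2)/C=C(\O[K])C[C@@H](CO[Si](C)(C)C(C)(C)C)C1 | intermediate
17 | methyl [(2S,4S,7R,8S)-4-[(tert-butyldimethylsilyloxy)methyl]-8-(4-methoxybenzyloxy)-10-methyl-6-oxo-2-(triisopropylsilyloxy)cyclodec-1(10)E-en-7-yl]acetate (germacrane numbering) | CC(C)[Si](C(C)C)(C(C)C)O[C@@H]1/C=C(C)/C[C@H](OCc2ccc(OC)cc2)[C@@H](CC(=O)OC)C(=O)C[C@@H](CO[Si](C)(C)C(C)(C)C)C1 | intermediate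
18 | cyclic mixed methyl ketal of 17 (tetrahydrofuran ring C4–C5–C6–O–C15; methoxy on C6; both ketal epimers) | CC(C)[Si](C(C)C)(C(C)C)O[C@@H]1/C=C(C)/C[C@H](OCc2ccc(OC)cc2)[C@@H](CC(=O)OC)C3(OC)C[C@@H](CO3)C1 | intermediate
19 | bridged 2,3-dihydrofuran (enol ether C5=C6; 4S) | CC(C)[Si](C(C)C)(C(C)C)O[C@@H]1/C=C(C)/C[C@H](OCc2ccc(OC)cc2)[C@@H](CC(=O)OC)C3=C[C@@H](CO3)C1 | intermediate
20 | (4R,5S,6R)-6-methoxy-5-phenylseleno tetrahydrofuran ketal, selenium cis to H4 (not isolated) | CC(C)[Si](C(C)C)(C(C)C)O[C@@H]1/C=C(C)/C[C@H](OCc2ccc(OC)cc2)[C@@H](CC(=O)OC)[C@]3(OC)[C@@H]([Se]c4ccccc4)[C@@H](CO3)C1 | intermediate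
21 | bridged (6S)-6-methoxy-2,5-dihydrofuran with C4=C5 | CC(C)[Si](C(C)C)(C(C)C)O[C@@H]1/C=C(C)/C[C@H](OCc2ccc(OC)cc2)[C@@H](CC(=O)OC)[C@]3(OC)C=C(CO3)C1 | intermediate
22 | cis-γ-hydroxy enone: 15-hydroxy-6-oxo ester with C15 cis to C6 on C4=C5 (not isolated) | CC(C)[Si](C(C)C)(C(C)C)O[C@@H]1/C=C(C)/C[C@H](OCc2ccc(OC)cc2)[C@@H](CC(=O)OC)C(=O)/C=C(\CO)C1 | intermediate
23 | (6R)-6,15-dihydroxy ester (not isolated) | CC(C)[Si](C(C)C)(C(C)C)O[C@@H]1/C=C(C)/C[C@H](OCc2ccc(OC)cc2)[C@@H](CC(=O)OC)[C@H](O)/C=C(\CO)C1 | intermediate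
24 | (2S,6R,7R,8S)-15-hydroxy-8-(4-methoxybenzyloxy)-2-(triisopropylsilyloxy)germacra-1(10),4-dien-12,6-olide | O=C1O[C@@H]2/C=C(\CO)C[C@H](O[Si](C(C)C)(C(C)C)C(C)C)/C=C(C)/C[C@H](OCc3ccc(OC)cc3)[C@H]2C1 | intermediate
25 | 15-O-tert-butyldimethylsilyl ether of 24 | O=C1O[C@@H]2/C=C(\CO[Si](C)(C)C(C)(C)C)C[C@H](O[Si](C(C)C)(C(C)C)C(C)C)/C=C(C)/C[C@H](OCc3ccc(OC)cc3)[C@H]2C1 | intermediate
26 | 11-(dimethylaminomethyl) lactone, C11 epimers (not isolated) | CN(C)CC1C(=O)O[C@@H]2/C=C(\CO[Si](C)(C)C(C)(C)C)C[C@H](O[Si](C(C)C)(C(C)C)C(C)C)/C=C(C)/C[C@H](OCc3ccc(OC)cc3)[C@@H]12 | intermediate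
27 | trimethylammonium iodide of 26 (not isolated) | C[N+](C)(C)CC1C(=O)O[C@@H]2/C=C(\CO[Si](C)(C)C(C)(C)C)C[C@H](O[Si](C(C)C)(C(C)C)C(C)C)/C=C(C)/C[C@H](OCc3ccc(OC)cc3)[C@@H]12.[I-] | intermediate
28 | (2S,6R,7R,8S)-15-(tert-butyldimethylsilyloxy)-8-(4-methoxybenzyloxy)-2-(triisopropylsilyloxy)germacra-1(10),4,11(13)-trien-12,6-olide | C=C1C(=O)O[C@@H]2/C=C(\CO[Si](C)(C)C(C)(C)C)C[C@H](O[Si](C(C)C)(C(C)C)C(C)C)/C=C(C)/C[C@H](OCc3ccc(OC)cc3)[C@@H]12 | intermediate
29 | (2S,6R,7R,8S)-15-(tert-butyldimethylsilyloxy)-8-hydroxy-2-(triisopropylsilyloxy)germacra-1(10),4,11(13)-trien-12,6-olide | C=C1C(=O)O[C@@H]2/C=C(\CO[Si](C)(C)C(C)(C)C)C[C@H](O[Si](C(C)C)(C(C)C)C(C)C)/C=C(C)/C[C@H](O)[C@@H]12 | intermediate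
30 | 8-O-angelate of 29 | C=C1C(=O)O[C@@H]2/C=C(\CO[Si](C)(C)C(C)(C)C)C[C@H](O[Si](C(C)C)(C(C)C)C(C)C)/C=C(C)/C[C@H](OC(=O)/C(C)=C\C)[C@@H]12 | intermediate
31 | (2S,6R,7R,8S)-8-angeloyloxy-2,15-dihydroxygermacra-1(10),4,11(13)-trien-12,6-olide | C=C1C(=O)O[C@@H]2/C=C(\CO)C[C@H](O)/C=C(C)/C[C@H](OC(=O)/C(C)=C\C)[C@@H]12 | intermediate
32 | (1R,2S,6R,7R,8S,10R)-8-angeloyloxy-1,10-epoxy-2,15-dihydroxygermacra-4,11(13)-dien-12,6-olide | C=C1C(=O)O[C@@H]2/C=C(\CO)C[C@H](O)[C@H]3O[C@]3(C)C[C@H](OC(=O)/C(C)=C\C)[C@@H]12 | target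

**Step count**
Total: 22 steps. Longest linear sequence: 21 steps (steps 1–9 and 11–22 from 1; step 10 makes the side reagent 12).

**Steps most likely to fail**

Step 12. The enolate 16 carries an alkoxy group on the β-carbon (C8) and may expel it, or exchange protons, before it is alkylated. The fallback removes the free enolate from the rearrangement. It sets out from 15, which is silylated (TMSCl, imidazole) to the trimethylsilyl ether of 15 F1. Heating F1 in a neutral medium (about 200 °C, base-washed glass) should bring about the same [3,3] shift as a thermal siloxy-Cope rearrangement and give the ten-membered trimethylsilyl enol ether F2 directly. Methyllithium at −78 °C then releases the lithium enolate F3 regiospecifically, and cold alkylation with methyl bromoacetate returns to the route at 17.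

Step 14. The oxocarbenium ion at C6 is formed without a nucleophilic solvent and may be captured across the ring by the C1=C10 alkene (re-closure to a six-membered ring), or may lose a proton toward C7. The fallback sets out from 17 and puts selenium on C5 before the ketal ring is made. Kinetic enolisation toward the C5 methylene (LDA, TMSCl, −78 °C) gives the trimethylsilyl enol ether of 17 F4, and PhSeCl gives the 5-phenylseleno ketone F5. Acidic methanol (CSA, MeOH) then removes the primary silyl group and closes the mixed ketal while C5 equilibrates to the epimer with selenium trans to C3. This is 20, where the fallback rejoins the route for the oxidation half of step 15.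

Step 16. Hydride delivery to C6 may come mainly from the other face and give the 6S alcohol, which would close to the cis-fused lactone. The fallback then forms the C6–O bond by substitution with inversion. It sets out from 21: the same hydrolysis and reduction give the 6-epi cis-fused lactone F6, and silylation of the primary hydroxyl gives its 15-O-silyl ether F7. Saponification gives the 6S hydroxy acid F8, kept as its triethylammonium salt so that it does not relactonise. Mitsunobu lactonisation (PPh3, DIAD) then lets the carboxylate displace the activated C6 oxygen with inversion, which returns to the route at 25.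

**Further compounds**
F1 | step 12 | trimethylsilyl ether of 15 | CC(C)(C)[Si](C)(C)OC[C@@H]1C[C@@](O[Si](C)(C)C)(/C=C/OCc2ccc(OC)cc2)[C@H](C(C)=C)[C@@H](O[Si](C(C)C)(C(C)C)C(C)C)C1
F2 | step 12 | ten-membered trimethylsilyl enol ether (C6–O, C6=C7) | CC(C)[Si](C(C)C)(C(C)C)O[C@@H]1/C=C(C)/C[C@H](OCc2ccc(OC)cc2)/C=C(\O[Si](C)(C)C)C[C@@H](CO[Si](C)(C)C(C)(C)C)C1
F3 | step 12 | lithium enolate of the ten-membered ketone | CC(C)[Si](C(C)C)(C(C)C)O[C@@H]1/C=C(C)/C[C@H](OCc2ccc(OC)cc2)/C=C(\O[Li])C[C@@H](CO[Si](C)(C)C(C)(C)C)C1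
F4 | step 14 | trimethylsilyl enol ether of 17 toward C5 (enol ether geometry not fixed) | CC(C)[Si](C(C)C)(C(C)C)O[C@@H]1/C=C(C)/C[C@H](OCc2ccc(OC)cc2)[C@@H](CC(=O)OC)C(O[Si](C)(C)C)=C[C@@H](CO[Si](C)(C)C(C)(C)C)C1
F5 | step 14 | 5-phenylseleno ketone (C5 epimers) | CC(C)[Si](C(C)C)(C(C)C)O[C@@H]1/C=C(C)/C[C@H](OCc2ccc(OC)cc2)[C@@H](CC(=O)OC)C(=O)C([Se]c3ccccc3)[C@@H](CO[Si](C)(C)C(C)(C)C)C1
F6 | step 16 | 6-epi (6S) cis-fused lactone with free 15-OH | O=C1O[C@H]2/C=C(\CO)C[C@H](O[Si](C(C)C)(C(C)C)C(C)C)/C=C(C)/C[C@H](OCc3ccc(OC)cc3)[C@H]2C1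
F7 | step 16 | 15-O-tert-butyldimethylsilyl ether of F6 | O=C1O[C@H]2/C=C(\CO[Si](C)(C)C(C)(C)C)C[C@H](O[Si](C(C)C)(C(C)C)C(C)C)/C=C(C)/C[C@H](OCc3ccc(OC)cc3)[C@H]2C1
F8 | step 16 | (6S)-6-hydroxy acid | CC(C)[Si](C(C)C)(C(C)C)O[C@@H]1/C=C(C)/C[C@H](OCc2ccc(OC)cc2)[C@@H](CC(=O)O)[C@@H](O)/C=C(\CO[Si](C)(C)C(C)(C)C)C1
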